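| flask | substrate | reagent in the second phase | remark | time | volume of the second phase over the first |
|---|---|---|---|---|---|
| grey | 0.15 M | 2 equiv | run made earlier |  |  |
| green | 0.60 M | 2 equiv | run made earlier |  |  |
| teal | 0.30 M | 3 equiv | run made earlier |  |  |
| flask | 0.30 M | 2.00 equiv |  | 1.5 h | 1.0 |

| run | time / min | target / % | substrate / % |
|---|---|---|---|
| grey | 12.0 | 3.2 | 65.9 |
| grey | 25.0 | 10.5 | 45.1 |
| grey | 40.0 | 14.5 | 29.4 |
| grey | 50.0 | 14.1 | 22.0 |
| grey | 60.0 | 12.5 | 16.0 |
| grey | 80.0 | 9.6 | 11.8 |
| grey | 90.0 | 10.6 | 7.4 |
| green | 5.00 | 3.6 | 57.1 |
| green | 15.0 | 8.1 | 25.3 |
| green | 25.0 | 10.6 | 12.7 |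
| green | 40.0 | 7.5 | 6.8 |
| green | 50.0 | 6.6 | 2.1 |
| green | 80.0 | 1.8 | 0.3 |
| green | 90.0 | 0.6 | 1.4 |
| teal | 8.00 | 4.7 | 59.3 |
| teal | 25.0 | 13.1 | 22.5 |
| teal | 40.0 | 11.3 | 12.7 |
| teal | 60.0 | 5.9 | 2.4 |
| teal | 90.0 | 2.8 | 0 |

(readings scatter by 1 percentage point)

- in the second phase: reagent in the second phase; everything else is in the first
- charges count per volume of the first phase; a concentration in a rate is the amount of a species over the volume of its own phase; every rate counts per litre of the first phase
- what was read earlier has a scatter of 1 percentage point, one standard deviation
- the earlier runs hold the two phases in the same ratio of volumes as the flask asked about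

- zeta: doubling the transfer coefficient of the reagent in the second phase, all else as stated
- epsilon: doubling the amount of reagent in the second phase, all else as stated

1. how much target there is at 1.5 h, in percent of the substrate charged
2. the change that raises the amount of target at 1.5 h, in percent of the substrate charged most ("none" if none brings more than 2 percentage points) (zeta / epsilon / none)
3. amount of target at 1.5 h, in percent of the substrate charged, after epsilon

**Early rise.** At early times target climbs in the grey run and later falls, which marks it as an intermediate of consecutive steps, with a peak time. The highest readings stand at 40.0 min in the grey run and 25.0 min in the green run, on a coarse grid and with their scatter. Between 0.15 M and 0.60 M, I read the peak time as falling with c(substrate) to the power 0.339, so the flask at 0.30 M should peak near 31.6 min.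

**Question reversed.** The overrun is 2.85, the asked time over the peak time. For a faster flask to gain target at the asked time, I want an overrun below one, with target still climbing then. This flask stands well above that. The teal run, with more reagent in the second phase, reads highest at 25.0 min, sooner than my peak time, so I expect epsilon to lose target.

**The forecast.** It gives 5%, then 2.2% after epsilon, and chooses none, holding that “More reagent or faster transfer speeds up the decay”.

**The flask.** It gives 3.44%, and 0.420% after epsilon; the choice is none, with zeta moving target by −1 percentage point and epsilon by −3 points.

    reagent in the reaction phase ⇌ reagent in the second phase, rate k1*([reagent in the reaction phase] - [reagent in the second phase]/K1) per volume of the first phase (partition coefficient = 0.590, kL = 0.0100 min⁻¹)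
    substrate + reagent in the reaction phase → target (k = 0.180 L mol⁻¹ min⁻¹)
    reagent in the reaction phase + target → over-reacted product (k = 0.250 L mol⁻¹ min⁻¹)
    target → over-reaction product (k = 0.00190 min⁻¹)
    2 substrate → homo dimer (k = 0.120 L mol⁻¹ min⁻¹)
    target ⇌ isomer of the product (K = 0.880, k = 0.00530 min⁻¹)

**Overrun applied.** In the flask, each step taken net, target is made 1.38 times as fast as it is used at 0.433 h, but 0.427 times as fast at 1.50 h, so the turn lies between, and the overrun of 2.85 stands above one. The neighbouring flask, the same but at 0.075 M of substrate, gets by my reckoning a peak time of 50.6 min from the same power, and so a smaller overrun of 1.78. It holds 13.8% of target, with 21% of substrate left.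

The readings stem from a simulated flask with constants of no real substance.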